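**Plan**

- Last cuts: the two dioxolanes and the allyl ester. Before that, the exocyclic C5=C bond of the vinylogous ester is cut to a C5 aldehyde (as its enol silane) and O-ethylated 5,5-dimethylfuran-2(5H)-one.
- Enabling feature (C3 = CH–CO2H, C4 = CH–CH2CHO, C5 = formyl-bearing alkene carbon): the chain carboxyl C–C3–C4–C5–formyl C has oxygen at both ends and folds back into a delta-lactone ring with C3 alpha and C4 beta.
- Key cut: C4–CH2 (acetal arm) and C3–C(=CH2) (alkenyl arm) are broken together, giving 5,6-dihydro-2H-pyran-2-one, an acetal Grignard reagent and a 2-bromoalkene.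
- Forward order: bromoalkene; three-component coupling on the lactone; lactone opening to an allyl ester; oxidation of the freed CH2OH; enol silane; condensation with the lactonium salt; deallylation; acetal hydrolysis. The lactone is a temporary ring and the dihydrofuran ring arrives intact.
- Stereochemistry: C4 from the chiral copper catalyst; C3 by anti delivery of the alkenyl group in the six-membered ring (trans, also the thermodynamic isomer); the E alkene by equilibration of the push–pull double bond.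

Key step: step 2

Assumption: the antipode of the ferrocenyl diphosphine that sends the alkyl group to the Re face of C4 of the lactone (leading to 4S) is identified in a first run; both antipodes are commercial. The acetal Grignard reagent is used as its commercial 0.5 M THF solution.

**Step 1**
Reactants: 1 2-(2-bromoethyl)-2-methyl-1,3-dioxolane; 2 2,3-dibromoprop-1-ene
Product: 4 2-(4-bromopent-4-en-1-yl)-2-methyl-1,3-dioxolane, via Grignard reagent 3 (not isolated)
Conditions: Mg, THF, 25 °C; then 2, CuI (5 mol%), THF, 0 °C → rt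
Reagents that add atoms: none
Why: Grignard formation followed by copper-catalysed allylic substitution (SN2/SN2′) on 2,3-dibromopropene is the standard route to 2-bromoalk-1-enes, and the vinylic C–Br bond and the ketal are inert under these conditions.

**Step 2**
Reactants: 5 5,6-dihydro-2H-pyran-2-one; 6 (1,3-dioxolan-2-ylmethyl)magnesium bromide; 4 2-(4-bromopent-4-en-1-yl)-2-methyl-1,3-dioxolane
Product: 9 (3R,4S)-4-(1,3-dioxolan-2-ylmethyl)-3-[5-(2-methyl-1,3-dioxolan-2-yl)pent-1-en-2-yl]tetrahydro-2H-pyran-2-one, via magnesium enolate 7 (not isolated), via zinc enolate 8 (not isolated)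
Conditions: CuBr·SMe2 (5 mol%), 1-[2-(diphenylphosphino)ferrocenyl]ethyldicyclohexylphosphine (Josiphos, 6 mol%, whichever enantiomer leads to 4S), t-BuOMe, −78 °C, slow addition of 6 (1.1 equiv); ZnCl2 (1.3 equiv, THF), −78 → 0 °C; 4 (1.5 equiv), Pd[P(t-Bu)3]2 (5 mol%), THF, 0 °C → rt; aq. NH4Cl
Reagents that add atoms: none
Why: Proposed new method: a chiral monovalent copper–diphosphine complex transfers the dioxolanylmethyl group to the Re face of C4 of the s-trans-locked enoate 5 and leaves magnesium enolate 7, which ZnCl2 converts into the less basic zinc enolate 8; zerovalent palladium then inserts into the C–Br bond of 4, the enolate transmetalates through carbon and reductive elimination forms the C3–alkenyl bond. The closest known reactions are the copper-catalysed asymmetric conjugate addition of Grignard reagents to unsaturated delta-lactones with enolate trapping and the palladium-catalysed alpha-arylation and alpha-alkenylation of zinc ester enolates (Reformatsky–Negishi type), merged here in one flask. No ring is closed; the lactone ring only serves as a template. C4 (S) is set by the ligand on copper, and C3 (R) by the substrate, the alkenyl group entering anti to the new C4 substituent to give the trans lactone, which is also the thermodynamic isomer should the alpha-centre equilibrate. The step needs 1,4- rather than 1,2-addition (copper catalysis, low temperature), a single alkenylation without migration of the 1,1-disubstituted alkene into conjugation (weakly basic zinc enolate, fast reductive elimination from the bulky phosphine complex) and oxidative addition only at the alkenyl bromide, the sole C–halogen bond present.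

**Step 3**
Reactants: 9 (3R,4S)-4-(1,3-dioxolan-2-ylmethyl)-3-[5-(2-methyl-1,3-dioxolan-2-yl)pent-1-en-2-yl]tetrahydro-2H-pyran-2-one
Product: 11 allyl (2R,3S)-3-(1,3-dioxolan-2-ylmethyl)-5-hydroxy-2-[5-(2-methyl-1,3-dioxolan-2-yl)pent-1-en-2-yl]pentanoate, via potassium carboxylate 10 (not isolated)
Conditions: KOH (1.05 equiv), THF/H2O, 0 °C; evaporate; allyl bromide, DMF, 0 °C → rt; used crude
Reagents that add atoms: potassium hydroxide, [K+].[OH-]; allyl bromide, C=CCBr
Why: Saponification of the delta-lactone with one equivalent of hydroxide and SN2 O-alkylation of the carboxylate salt give the hydroxy ester without a base strong enough to deprotonate the alcohol or the allylic alpha-centre, so C3 is carried over unchanged.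

**Step 4**
Reactants: 11 allyl (2R,3S)-3-(1,3-dioxolan-2-ylmethyl)-5-hydroxy-2-[5-(2-methyl-1,3-dioxolan-2-yl)pent-1-en-2-yl]pentanoate
Product: 12 allyl (2R,3S)-3-(1,3-dioxolan-2-ylmethyl)-2-[5-(2-methyl-1,3-dioxolan-2-yl)pent-1-en-2-yl]-5-oxopentanoate
Conditions: Dess–Martin periodinane, CH2Cl2, 0 °C → rt
Reagents that add atoms: none
Why: Dess–Martin oxidation turns the primary alcohol into the aldehyde under neutral, non-epimerising conditions and removes the hydroxyl before it can relactonise.

**Step 5**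
Reactants: 12 allyl (2R,3S)-3-(1,3-dioxolan-2-ylmethyl)-2-[5-(2-methyl-1,3-dioxolan-2-yl)pent-1-en-2-yl]-5-oxopentanoate
Product: 13 allyl (2R,3R)-5-[(tert-butyldimethylsilyl)oxy]-3-(1,3-dioxolan-2-ylmethyl)-2-[5-(2-methyl-1,3-dioxolan-2-yl)pent-1-en-2-yl]pent-4-enoate (E/Z mixture at the enol ether; the descriptor at C3 changes by priority only)
Conditions: TBSOTf (1.15 equiv), Et3N (2 equiv), CH2Cl2, −78 → −20 °C
Reagents that add atoms: tert-butyldimethylsilyl trifluoromethanesulfonate, CC(C)(C)[Si](C)(C)OS(=O)(=O)C(F)(F)F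
Why: Soft enolisation with a silyl triflate and an amine converts the aldehyde, which has a single alpha-methylene, into its enol silane, while the ester is not silylated at low temperature and Et3N tempers the silyl triflate enough to leave the dioxolanes closed.

**Step 6**
Reactants: 14 5,5-dimethylfuran-2(5H)-one
Product: 15 2-ethoxy-5,5-dimethyl-5H-furan-1-ium tetrafluoroborate
Conditions: Et3OBF4 (1.0 equiv), CH2Cl2, rt; precipitation with dry Et2O, used at once
Reagents that add atoms: triethyloxonium tetrafluoroborate, CC[O+](CC)CC.F[B-](F)(F)F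
Why: O-Alkylation of a lactone carbonyl by a trialkyloxonium salt is the classical entry to lactonium (dialkoxycarbenium) tetrafluoroborates, and the gem-dimethyl group prevents aromatisation to a 2-ethoxyfuran.

**Step 7**
Reactants: 13 allyl (2R,3R)-5-[(tert-butyldimethylsilyl)oxy]-3-(1,3-dioxolan-2-ylmethyl)-2-[5-(2-methyl-1,3-dioxolan-2-yl)pent-1-en-2-yl]pent-4-enoate; 15 2-ethoxy-5,5-dimethyl-5H-furan-1-ium tetrafluoroborate
Product: 17 allyl (2R,3S)-3-[(1E)-1-(5,5-dimethylfuran-2(5H)-ylidene)-2-oxoethyl]-4-(1,3-dioxolan-2-yl)-2-[5-(2-methyl-1,3-dioxolan-2-yl)pent-1-en-2-yl]butanoate, via ethoxy ketal aldehyde 16 (not isolated)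
Conditions: 15 (1.3 equiv), 2,6-di-tert-butylpyridine (0.2 equiv), CH2Cl2, −78 → −40 °C; then Et3N (3 equiv), −40 °C → rt
Reagents that add atoms: none
Why: Proposed new method: the enol silane should attack ring carbon 2 of the dialkoxycarbenium ion 15 (the gem-dimethyl group shields the vinylogous ring carbon 4) while BF4− delivers fluoride to silicon, giving the mixed ketal aldehyde 16, from which Et3N removes the acidic alpha-hydrogen and expels ethanol (E1cB) to the push–pull vinylogous ester, whose low C=C rotation barrier should let the geometry settle on the E isomer with the bulky C4 branch beside the ring oxygen; the closest known reactions are the Mukaiyama-type addition of enol silanes to orthoester-derived and other heteroatom-stabilised carbenium ions and the condensation of O-alkyl lactonium salts with C–H acids to 2-alkylidene oxacycles.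

**Step 8**
Reactants: 17 allyl (2R,3S)-3-[(1E)-1-(5,5-dimethylfuran-2(5H)-ylidene)-2-oxoethyl]-4-(1,3-dioxolan-2-yl)-2-[5-(2-methyl-1,3-dioxolan-2-yl)pent-1-en-2-yl]butanoate
Product: 18 (2R,3S)-3-[(1E)-1-(5,5-dimethylfuran-2(5H)-ylidene)-2-oxoethyl]-4-(1,3-dioxolan-2-yl)-2-[5-(2-methyl-1,3-dioxolan-2-yl)pent-1-en-2-yl]butanoic acid
Conditions: Pd(PPh3)4 (5 mol%), sodium p-toluenesulfinate (1.3 equiv), THF/MeOH, rt; then 0.1 M aq. HCl to pH 4, 0 °C
Reagents that add atoms: none
Why: Zerovalent palladium ionises the unhindered allyl ester to a pi-allyl complex that the sulfinate captures irreversibly (Tsuji–Trost deallylation) under neutral conditions that should leave the acetals, the vinylogous ester and the alpha-centre untouched.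

**Step 9**
Reactants: 18 (2R,3S)-3-[(1E)-1-(5,5-dimethylfuran-2(5H)-ylidene)-2-oxoethyl]-4-(1,3-dioxolan-2-yl)-2-[5-(2-methyl-1,3-dioxolan-2-yl)pent-1-en-2-yl]butanoic acid
Product: 19 (2R,3S)-3-[(1E)-1-(5,5-dimethylfuran-2(5H)-ylidene)-2-oxoethyl]-5-oxo-2-(6-oxohept-1-en-2-yl)pentanoic acid (CNP0150297.1)
Conditions: 1 M aq. HCl/THF (1:4), 0 °C → rt
Reagents that add atoms: water, O
Why: Acid-catalysed acetal hydrolysis releases the ketone and the aldehyde; any hydrolytic opening of the vinylogous ester is reversible and should reclose to the conjugated five-membered ring, which also keeps the exocyclic alkene in its more stable E form.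

**Compound list**

1 | 2-(2-bromoethyl)-2-methyl-1,3-dioxolane | BrCCC1(C)OCCO1 | starting material
2 | 2,3-dibromoprop-1-ene | C=C(Br)CBr | starting material
3 | [2-(2-methyl-1,3-dioxolan-2-yl)ethyl]magnesium bromide | Br[Mg]CCC1(C)OCCO1 | intermediate (not isolated)
4 | 2-(4-bromopent-4-en-1-yl)-2-methyl-1,3-dioxolane | C=C(Br)CCCC1(C)OCCO1 | intermediate
5 | 5,6-dihydro-2H-pyran-2-one | O=C1C=CCCO1 | starting material
6 | (1,3-dioxolan-2-ylmethyl)magnesium bromide | Br[Mg]CC1OCCO1 | starting material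
7 | bromomagnesium (4S)-4-(1,3-dioxolan-2-ylmethyl)-5,6-dihydro-4H-pyran-2-olate | Br[Mg]OC1=C[C@H](CC2OCCO2)CCO1 | intermediate (not isolated)
8 | chlorozinc (4S)-4-(1,3-dioxolan-2-ylmethyl)-5,6-dihydro-4H-pyran-2-olate | Cl[Zn]OC1=C[C@H](CC2OCCO2)CCO1 | intermediate (not isolated)
9 | (3R,4S)-4-(1,3-dioxolan-2-ylmethyl)-3-[5-(2-methyl-1,3-dioxolan-2-yl)pent-1-en-2-yl]tetrahydro-2H-pyran-2-one (trans) | C=C(CCCC1(C)OCCO1)[C@@H]2C(=O)OCC[C@H]2CC3OCCO3 | intermediate
10 | potassium (2R,3S)-3-(1,3-dioxolan-2-ylmethyl)-5-hydroxy-2-[5-(2-methyl-1,3-dioxolan-2-yl)pent-1-en-2-yl]pentanoate | C=C(CCCC1(C)OCCO1)[C@H](C(=O)[O-])[C@H](CC2OCCO2)CCO.[K+] | intermediate (not isolated)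
11 | allyl (2R,3S)-3-(1,3-dioxolan-2-ylmethyl)-5-hydroxy-2-[5-(2-methyl-1,3-dioxolan-2-yl)pent-1-en-2-yl]pentanoate | C=C(CCCC1(C)OCCO1)[C@H](C(=O)OCC=C)[C@H](CC2OCCO2)CCO | intermediate
12 | allyl (2R,3S)-3-(1,3-dioxolan-2-ylmethyl)-2-[5-(2-methyl-1,3-dioxolan-2-yl)pent-1-en-2-yl]-5-oxopentanoate | C=C(CCCC1(C)OCCO1)[C@H](C(=O)OCC=C)[C@H](CC2OCCO2)CC=O | intermediate
13 | allyl (2R,3R)-5-[(tert-butyldimethylsilyl)oxy]-3-(1,3-dioxolan-2-ylmethyl)-2-[5-(2-methyl-1,3-dioxolan-2-yl)pent-1-en-2-yl]pent-4-enoate (E/Z mixture) | C=C(CCCC1(C)OCCO1)[C@H](C(=O)OCC=C)[C@H](CC2OCCO2)C=CO[Si](C)(C)C(C)(C)C | intermediate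
14 | 5,5-dimethylfuran-2(5H)-one | CC1(C)OC(=O)C=C1 | starting material
15 | 2-ethoxy-5,5-dimethyl-5H-furan-1-ium tetrafluoroborate | CCOC1=[O+]C(C)(C)C=C1.F[B-](F)(F)F | intermediate
16 | allyl (2R,3R)-4-(1,3-dioxolan-2-yl)-3-[1-(2-ethoxy-5,5-dimethyl-2,5-dihydrofuran-2-yl)-2-oxoethyl]-2-[5-(2-methyl-1,3-dioxolan-2-yl)pent-1-en-2-yl]butanoate (epimers at the two new sp3 carbons) | C=C(CCCC1(C)OCCO1)[C@H](C(=O)OCC=C)[C@H](CC2OCCO2)C(C=O)C3(OCC)C=CC(C)(C)O3 | intermediate (not isolated)
17 | allyl (2R,3S)-3-[(1E)-1-(5,5-dimethylfuran-2(5H)-ylidene)-2-oxoethyl]-4-(1,3-dioxolan-2-yl)-2-[5-(2-methyl-1,3-dioxolan-2-yl)pent-1-en-2-yl]butanoate | C=C(CCCC1(C)OCCO1)[C@H](C(=O)OCC=C)[C@H](CC2OCCO2)/C(C=O)=C3/C=CC(C)(C)O3 | intermediate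
18 | (2R,3S)-3-[(1E)-1-(5,5-dimethylfuran-2(5H)-ylidene)-2-oxoethyl]-4-(1,3-dioxolan-2-yl)-2-[5-(2-methyl-1,3-dioxolan-2-yl)pent-1-en-2-yl]butanoic acid | C=C(CCCC1(C)OCCO1)[C@H](C(=O)O)[C@H](CC2OCCO2)/C(C=O)=C3/C=CC(C)(C)O3 | intermediate
19 | (2R,3S)-3-[(1E)-1-(5,5-dimethylfuran-2(5H)-ylidene)-2-oxoethyl]-5-oxo-2-(6-oxohept-1-en-2-yl)pentanoic acid | C=C(CCCC(C)=O)[C@H](C(=O)O)[C@H](CC=O)/C(C=O)=C1/C=CC(C)(C)O1 | target

**Count and risks**

Total steps: 9. Longest linear sequence: 8 steps (1 → 4 → 9 → 11 → 12 → 13 → 17 → 18 → 19).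

Steps most likely to fail:

1. Step 2. The THF brought in with the Grignard reagent may erode the facial selectivity. The copper and magnesium salts may stall transmetalation or coupling. The new 1,1-disubstituted alkene may migrate into conjugation. The fallback sets out from 5 and 6 and returns at 9, using two separate known operations. The conjugate addition is run alone under the same copper catalysis and enolate 7 is protonated with aqueous NH4Cl to give (4S)-4-(1,3-dioxolan-2-ylmethyl)tetrahydro-2H-pyran-2-one F1, which is purified. F1 is deprotonated with LiN(SiMe3)2 in THF at −78 °C to its lithium enolate F2, transmetalated with ZnCl2 to 8 and coupled with 4 under Pd[P(t-Bu)3]2 catalysis to give 9.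

2. Step 7. The enol silane may attack the vinylogous position of the lactonium ion. The BF3 released may open a dioxolane, followed by Prins-type capture by the 1,1-disubstituted alkene. Ethanol loss may be incomplete. The fallback sets out from 13 and returns at 17, using known reactions only. 2-Methylbut-3-yn-2-ol is silylated (Et3SiCl, imidazole) to triethyl[(2-methylbut-3-yn-2-yl)oxy]silane F3. F3 is deprotonated with n-BuLi to the lithium acetylide F4 and formylated with DMF to 4-methyl-4-[(triethylsilyl)oxy]pent-2-ynal F5. Mukaiyama aldol addition of 13 to F5 (BF3·OEt2, CH2Cl2, −78 °C) should give the beta-hydroxy aldehyde F6. Dess–Martin oxidation gives the 2-acyl aldehyde F7. Semi-hydrogenation over Pd/CaCO3 poisoned with Pb(OAc)2 and quinoline gives the (Z)-enone F8. HF·pyridine then removes the silyl group, the tertiary alcohol closes onto the ketone to the hemiketal F9 (not isolated), and loss of water gives 17.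

3. Step 9. The aldehyde dioxolane may hydrolyse too slowly, so that the acid strength needed allows carbonyl-ene or Prins cyclisation of the freed aldehyde onto the 1,1-disubstituted alkene, or epimerisation at C3. The fallback sets out from 17 and returns at 19, with a staged, largely non-hydrolytic unmasking. Et3SiOTf and 2,4,6-collidine (CH2Cl2, 0 °C) should open only the aldehyde acetal to the collidinium triflate F10 (not isolated). Water then gives the aldehyde ketal ester F11. The more labile ketone ketal is removed with PPTS in wet THF to give the keto dialdehyde ester F12. Deallylation as in step 8 gives 19.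

**Further compounds**

F1 | step 2 | (4S)-4-(1,3-dioxolan-2-ylmethyl)tetrahydro-2H-pyran-2-one | O=C1C[C@H](CC2OCCO2)CCO1
F2 | step 2 | lithium (4S)-4-(1,3-dioxolan-2-ylmethyl)-5,6-dihydro-4H-pyran-2-olate | [Li]OC1=C[C@H](CC2OCCO2)CCO1
F3 | step 7 | triethyl[(2-methylbut-3-yn-2-yl)oxy]silane | C#CC(C)(C)O[Si](CC)(CC)CC
F4 | step 7 | {3-methyl-3-[(triethylsilyl)oxy]but-1-yn-1-yl}lithium | [Li]C#CC(C)(C)O[Si](CC)(CC)CC
F5 | step 7 | 4-methyl-4-[(triethylsilyl)oxy]pent-2-ynal | O=CC#CC(C)(C)O[Si](CC)(CC)CC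
F6 | step 7 | allyl (2R,3R)-4-(1,3-dioxolan-2-yl)-3-{1-formyl-2-hydroxy-5-methyl-5-[(triethylsilyl)oxy]hex-3-yn-1-yl}-2-[5-(2-methyl-1,3-dioxolan-2-yl)pent-1-en-2-yl]butanoate (epimers at the two new carbons) | C=C(CCCC1(C)OCCO1)[C@H](C(=O)OCC=C)[C@H](CC2OCCO2)C(C=O)C(O)C#CC(C)(C)O[Si](CC)(CC)CC
F7 | step 7 | allyl (2R,3R)-4-(1,3-dioxolan-2-yl)-3-{1-formyl-5-methyl-2-oxo-5-[(triethylsilyl)oxy]hex-3-yn-1-yl}-2-[5-(2-methyl-1,3-dioxolan-2-yl)pent-1-en-2-yl]butanoate | C=C(CCCC1(C)OCCO1)[C@H](C(=O)OCC=C)[C@H](CC2OCCO2)C(C=O)C(=O)C#CC(C)(C)O[Si](CC)(CC)CC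
F8 | step 7 | allyl (2R,3R)-4-(1,3-dioxolan-2-yl)-3-{(3Z)-1-formyl-5-methyl-2-oxo-5-[(triethylsilyl)oxy]hex-3-en-1-yl}-2-[5-(2-methyl-1,3-dioxolan-2-yl)pent-1-en-2-yl]butanoate | C=C(CCCC1(C)OCCO1)[C@H](C(=O)OCC=C)[C@H](CC2OCCO2)C(C=O)C(=O)/C=C\C(C)(C)O[Si](CC)(CC)CC
F9 | step 7 | allyl (2R,3R)-4-(1,3-dioxolan-2-yl)-3-[1-(2-hydroxy-5,5-dimethyl-2,5-dihydrofuran-2-yl)-2-oxoethyl]-2-[5-(2-methyl-1,3-dioxolan-2-yl)pent-1-en-2-yl]butanoate | C=C(CCCC1(C)OCCO1)[C@H](C(=O)OCC=C)[C@H](CC2OCCO2)C(C=O)C3(O)C=CC(C)(C)O3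
F10 | step 9 | 2,4,6-trimethylpyridinium triflate formed from 17 by opening of the aldehyde dioxolane, carrying the 2-[(triethylsilyl)oxy]ethoxy group on the former acetal carbon | C=C(CCCC1(C)OCCO1)[C@H](C(=O)OCC=C)[C@H](CC(OCCO[Si](CC)(CC)CC)[n+]2c(C)cc(C)cc2C)/C(C=O)=C3/C=CC(C)(C)O3.[O-]S(=O)(=O)C(F)(F)F
F11 | step 9 | allyl (2R,3S)-3-[(1E)-1-(5,5-dimethylfuran-2(5H)-ylidene)-2-oxoethyl]-2-[5-(2-methyl-1,3-dioxolan-2-yl)pent-1-en-2-yl]-5-oxopentanoate | C=C(CCCC1(C)OCCO1)[C@H](C(=O)OCC=C)[C@H](CC=O)/C(C=O)=C2/C=CC(C)(C)O2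
F12 | step 9 | allyl (2R,3S)-3-[(1E)-1-(5,5-dimethylfuran-2(5H)-ylidene)-2-oxoethyl]-5-oxo-2-(6-oxohept-1-en-2-yl)pentanoate | C=C(CCCC(C)=O)[C@H](C(=O)OCC=C)[C@H](CC=O)/C(C=O)=C1/C=CC(C)(C)O1
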